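Beside the starting material the free catalyst is a trace, 0.50 mM against 0.050 M, so we ask what that trace is worth in target.

| flask | starting material | reagent | capture agent | protic impurity | free catalyst | remark | time |
|---|---|---|---|---|---|---|---|
| Wednesday's | 0.050 M | 0.050 M | 5 mM | 0.015 M | 0.50 mM | the very flask that is asked about, followed so far |  |
| flask | 0.050 M | 0.0500 M | 5.00 mM | 0.0150 M | 0.50 mM |  | 15 h |

Wednesday's run (percent of the starting material charged)

| time / h | target / % | starting material / % |
|---|---|---|
| 1.50 | 29.0 | 40.6 |
| 4.00 | 37.5 | 31.7 |
| 8.00 | 39.6 | 29.9 |
| 12.0 | 39.4 | 29.5 |

(each reading ± 0.5 percentage points)

- south-east: change nothing and wait 8.0 h more
- north-east: at 15 h add free catalyst, 50.0% of the amount charged, then wait 8.0 h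
- west: at 15 h add reagent, 50.0% of the amount charged, then wait 8.0 h
- east: at 15 h take out 90% of the target then present, then wait 8.0 h

- what is taken out of target is counted as made
- the analysis behind the earlier runs scatters by 0.5 percentage points, standard deviation
- additions bring no volume worth counting

* target, in percent of the starting material first charged, at 15 h
* the option that brings most further target ("none" if no option brings more than 2 percentage points) (south-east / north-east / west / east / none)
* target present, with what was taken out counted in, in percent of the starting material first charged, after south-east
* target present, with what was taken out counted in, in percent of the starting material first charged, after west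

We build this flask up one process at a time. Take the main step first: starting material and reagent are charged one to one and meet on the catalyst, which leaves room for 100% target. Now add the protic impurity. Its 0.0150 M is 30.0% of the starting material, and the first reading at 1.50 h already lacks 30.4% from the balance of target and starting material. We therefore read one starting material lost per impurity, and the room falls to 70.0%.

Yet target reads 39.6% at 8.00 h and 39.4% at 12.0 h, a change of 0.2 percentage points against a scatter of 0.5 points, with 29.5% of the starting material still free. So we add a third process, as our own assumption: the capture agent takes up the catalyst for good. The capture agent stands at ten times the catalyst, and taking up the whole catalyst costs it 10.0% of its charge, so [capture agent] stays close to its charge and the catalyst's death is roughly pseudo-first-order. We treat that death as a small correction to each round: every round carries a small chance of losing the catalyst.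

That gives a quantity to carry, the round count (turnover number), meaning target made per catalyst charged before the catalyst stops, as read at 12.0 h: 39.4. On this assumption target at 15 h stays near 39.4%, and we expect no further target from waiting, from reagent or from removing target. Adding 0.250 mM of free catalyst should buy 20 points, and the free starting material has room for that. We pick north-east.

The forecast gives 39.5% at 15 h, 39.6% after south-east and 49% after west, and it picks west. It weighs an equilibrium against a dying catalyst and says “the runs cannot separate them”. Our reckoning parts from it on the option.

The flask gives 39.4% at 15 h, 39.4% after south-east and 39.4% after west, and the best option is north-east, which brings 19 points and ends at 57.9%.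

    catalyst intermediate A ⇌ catalyst intermediate B (K = 0.490, k = 96.9 h⁻¹)
    reagent + catalyst intermediate B ⇌ catalyst intermediate C (K = 43.0 L mol⁻¹, k = 27600 L mol⁻¹ h⁻¹)
    starting material + free catalyst → catalyst intermediate A (k = 2600 L mol⁻¹ h⁻¹)
    starting material + protic impurity → quenched substrate (k = 619 L mol⁻¹ h⁻¹)
    catalyst intermediate C → free catalyst + target (k = 7230 h⁻¹)
    catalyst intermediate A + capture agent → trapped intermediate (k = 433 L mol⁻¹ h⁻¹)

In this flask at 15.0 h the catalyst stands as trapped intermediate, >99.9% of its charge, while 61% of the reagent remains. The round count of 39.4 on the added catalyst gave 20 points, against the 19 points found. In a second flask, like this one but charged with 3.0 × 10⁻⁴ M of free catalyst, the same count gives 23.6%, and that flask holds 23.5% target with 46% of its starting material left.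

Readings and results are simulated on assumed constants; the scatter is artificial.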